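**Plan**
- Retrosynthetic cuts: first the three O–Si bonds, then the aryl ketone bond C4–C4a of ring C, then the ether bond O1–C2, then C6–geranyl on ring A and C2–C3 of the side chain.
- Forward: ring A piece 3 (one step from phloroglucinol) and ring B piece 9 (three steps from methyl syringate) are joined at O1–C2 by a Mitsunobu reaction. After silylation, ring C is closed last by acylation of ring A at C4a, and fluoride frees the three phenols.
- Enabling feature: in ring A the geranyl carbon C6 is para to C8a (the carbon bearing O1) and sits between the oxygenated C5 and C7. The aryl ether 11 therefore has a local twofold axis through C8a···C6, its two ortho carbons (future C4a and C8) are interchangeable, and closure can only give the 6-geranyl-5,7-dioxygenated chromanone.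
- Stereochemistry: C2 (S) comes from catalyst-controlled transfer hydrogenation to the (R)-carbinol 9 followed by SN2 inversion in the Mitsunobu step. The ring closure does not touch C2, and the E olefin is that of geraniol.

Key step: step 7

Remark: C2 of the target is read as S from the SMILES, and the facial sense of step 4 is assigned by the acetophenone model (the enantiomeric ligand would be used if the carbinol proved to be S). TBS = tert-butyldimethylsilyl; geranyl = (2E)-3,7-dimethylocta-2,6-dien-1-yl.

**Route**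

Step 1
Reactants: 1 phloroglucinol (benzene-1,3,5-triol); 2 geraniol [(2E)-3,7-dimethylocta-2,6-dien-1-ol]
Product: 3 2-geranylphloroglucinol {2-[(2E)-3,7-dimethylocta-2,6-dien-1-yl]benzene-1,3,5-triol}
Conditions: BF3·OEt2 (cat.), 1,4-dioxane, rt, 1 in excess
Reagents that add atoms: none
Why: Friedel–Crafts allylation in which the BF3-activated allylic alcohol alkylates the very nucleophilic, threefold-symmetric triol at carbon through its primary terminus, so only one mono-C-geranyl isomer is possible, the E olefin of geraniol should be carried over, and the excess of 1 limits double alkylation.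

Step 2
Reactants: 4 methyl syringate (methyl 4-hydroxy-3,5-dimethoxybenzoate)
Product: 5 methyl 4-(TBS-oxy)-3,5-dimethoxybenzoate
Conditions: TBSCl, imidazole, DMF, rt
Reagents that add atoms: tert-butyldimethylsilyl chloride (TBSCl), CC(C)(C)[Si](C)(C)Cl
Why: Standard silylation of a phenol, which masks the acidic 4-OH for the enolate chemistry and gives an ether that fluoride removes at the end together with the others.

Step 3
Reactants: 5 methyl 4-(TBS-oxy)-3,5-dimethoxybenzoate; 6 N,N-dimethylacetamide
Product: 8 3-[4-(TBS-oxy)-3,5-dimethoxyphenyl]-N,N-dimethyl-3-oxopropanamide, via lithium enolate of N,N-dimethylacetamide 7 (not isolated)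
Conditions: 6, LiN(iPr)2 (2.2 equiv), THF, −78 °C; then 5, −78 → 0 °C; AcOH quench
Reagents that add atoms: lithium diisopropylamide, [Li+].CC(C)[N-]C(C)C (lithium held only in 7)
Why: Crossed Claisen condensation in which the amide enolate acylates the non-enolisable aryl ester and the β-keto amide is drained as its own enolate (hence two equivalents of base), which should prevent over-addition.

Step 4
Reactants: 8 3-[4-(TBS-oxy)-3,5-dimethoxyphenyl]-N,N-dimethyl-3-oxopropanamide
Product: 9 (3R)-3-[4-(TBS-oxy)-3,5-dimethoxyphenyl]-3-hydroxy-N,N-dimethylpropanamide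
Conditions: RuCl[(R,R)-TsDPEN](p-cymene) (1 mol %), HCO2H/Et3N (5:2), DMF, 30 °C
Reagents that add atoms: none
Why: Noyori–Ikariya asymmetric transfer hydrogenation of an aryl ketone, in which the (R,R)-ligand should deliver hydride to the Si face (aryl group in the CH/π pocket, as with acetophenone) and so set the carbinol centre as R.

Step 5
Reactants: 9 (3R)-3-[4-(TBS-oxy)-3,5-dimethoxyphenyl]-3-hydroxy-N,N-dimethylpropanamide; 3 2-geranylphloroglucinol
Product: 10 (3S)-3-(4-geranyl-3,5-dihydroxyphenoxy)-3-[4-(TBS-oxy)-3,5-dimethoxyphenyl]-N,N-dimethylpropanamide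
Conditions: PPh3, DIAD, THF, 0 °C → rt, 3 in excess
Reagents that add atoms: none
Why: Mitsunobu etherification in which the phenol displaces the benzylic oxyphosphonium by SN2 with inversion (R carbinol to S ether, the future C2), and the C5 hydroxyl of 3, the only one without an ortho substituent, should react in preference to the two hydroxyls that flank the geranyl chain.

Step 6
Reactants: 10 (3S)-3-(4-geranyl-3,5-dihydroxyphenoxy)-3-[4-(TBS-oxy)-3,5-dimethoxyphenyl]-N,N-dimethylpropanamide
Product: 11 (3S)-3-[3,5-bis(TBS-oxy)-4-geranylphenoxy]-3-[4-(TBS-oxy)-3,5-dimethoxyphenyl]-N,N-dimethylpropanamide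
Conditions: TBSCl, imidazole, DMF, rt
Reagents that add atoms: tert-butyldimethylsilyl chloride (TBSCl), CC(C)(C)[Si](C)(C)Cl
Why: Standard silylation of phenols, which blocks O-triflation in step 7, keeps ring A electron-rich and keeps its two ortho carbons equivalent.

Step 7
Reactants: 11 (3S)-3-[3,5-bis(TBS-oxy)-4-geranylphenoxy]-3-[4-(TBS-oxy)-3,5-dimethoxyphenyl]-N,N-dimethylpropanamide
Product: 14 (2S)-5,7-bis(TBS-oxy)-2-[4-(TBS-oxy)-3,5-dimethoxyphenyl]-6-geranyl-2,3-dihydro-4H-chromen-4-one, via O-triflyl iminium triflate 12 (not isolated), via ring-C iminium triflate 13 (not isolated)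
Conditions: Tf2O, 2-fluoropyridine, CH2Cl2 (0.02 M), −78 → 0 °C; then sat. aq. NaHCO3, THF, rt
Reagents that add atoms: water, O (carbonyl oxygen of 14); trifluoromethanesulfonic anhydride (Tf2O), O=S(=O)(OS(=O)(=O)C(F)(F)F)C(F)(F)F (atoms held only in 12 and 13)
Why: Tf2O turns the tertiary amide into the O-triflyl iminium triflate 12, whose iminium carbon is attacked by an ortho carbon of the trioxygenated ring A; loss of the ring proton (taken up by 2-fluoropyridine, so no free TfOH reaches the olefins or silyl ethers) and of triflate gives the ring-C iminium 13, and bicarbonate water then exchanges NMe2 for the carbonyl oxygen. The closest known reaction type is the Vilsmeier–Haack ketone synthesis in its intramolecular form, the Friedel–Crafts-type cyclisation of electron-rich arenes onto Tf2O-activated tertiary amides. Ring C closes in the 6-exo-trig mode, the arene carbon adding to a C=N+ bond that stays outside the new six-membered ring. No stereocenter is formed: C2 is an ether carbon remote from the reacting centres, and the non-basic medium should give no enolate or enamine long-lived enough to expel the aryloxide, so the S configuration should be carried through. The step needs site selectivity on ring A (6- versus 8-geranyl), selectivity for ring A over ring B, and tolerance of the geranyl olefins. The first is secured by the local twofold axis of the 3,5-bis(silyloxy)-4-geranylphenoxy group (both ortho carbons give the same product), the second by the higher nucleophilicity of the trioxygenated ring and the six- over five-membered closure (ring B could only give an indanone), the third by the buffered, proton-free electrophile.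

Step 8
Reactants: 14 (2S)-5,7-bis(TBS-oxy)-2-[4-(TBS-oxy)-3,5-dimethoxyphenyl]-6-geranyl-2,3-dihydro-4H-chromen-4-one
Product: 15 (2S)-5,7-dihydroxy-2-(4-hydroxy-3,5-dimethoxyphenyl)-6-geranyl-2,3-dihydro-4H-chromen-4-one (target)
Conditions: Bu4NF, AcOH (1:1), THF, 0 °C
Reagents that add atoms: none
Why: Fluoride cleaves the three aryl silyl ethers while acetic acid buffers the phenoxides, so the flavanone should not open to the chalcone (no epimerisation at C2) and the geranyl chain next to the freed ortho hydroxyls is never exposed to strong acid.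

**Compound list**
1 | phloroglucinol (benzene-1,3,5-triol) | Oc1cc(O)cc(O)c1 | starting material
2 | geraniol [(2E)-3,7-dimethylocta-2,6-dien-1-ol] | CC(C)=CCC/C(C)=C/CO | starting material
3 | 2-geranylphloroglucinol {2-[(2E)-3,7-dimethylocta-2,6-dien-1-yl]benzene-1,3,5-triol} | Oc1cc(O)c(C/C=C(\C)CCC=C(C)C)c(O)c1 | intermediate
4 | methyl syringate (methyl 4-hydroxy-3,5-dimethoxybenzoate) | COC(=O)c1cc(OC)c(O)c(OC)c1 | starting material
5 | methyl 4-[(tert-butyldimethylsilyl)oxy]-3,5-dimethoxybenzoate | COC(=O)c1cc(OC)c(O[Si](C)(C)C(C)(C)C)c(OC)c1 | intermediate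
6 | N,N-dimethylacetamide | CC(=O)N(C)C | starting material
7 | lithium enolate of N,N-dimethylacetamide (formed in the flask, not isolated) | [Li+].[O-]C(=C)N(C)C | intermediate
8 | 3-{4-[(tert-butyldimethylsilyl)oxy]-3,5-dimethoxyphenyl}-N,N-dimethyl-3-oxopropanamide | CN(C)C(=O)CC(=O)c1cc(OC)c(O[Si](C)(C)C(C)(C)C)c(OC)c1 | intermediate
9 | (3R)-3-{4-[(tert-butyldimethylsilyl)oxy]-3,5-dimethoxyphenyl}-3-hydroxy-N,N-dimethylpropanamide | CN(C)C(=O)C[C@@H](O)c1cc(OC)c(O[Si](C)(C)C(C)(C)C)c(OC)c1 | intermediate
10 | (3S)-3-{4-[(2E)-3,7-dimethylocta-2,6-dien-1-yl]-3,5-dihydroxyphenoxy}-3-{4-[(tert-butyldimethylsilyl)oxy]-3,5-dimethoxyphenyl}-N,N-dimethylpropanamide | CN(C)C(=O)C[C@H](Oc1cc(O)c(C/C=C(\C)CCC=C(C)C)c(O)c1)c1cc(OC)c(O[Si](C)(C)C(C)(C)C)c(OC)c1 | intermediate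
11 | (3S)-3-{3,5-bis[(tert-butyldimethylsilyl)oxy]-4-[(2E)-3,7-dimethylocta-2,6-dien-1-yl]phenoxy}-3-{4-[(tert-butyldimethylsilyl)oxy]-3,5-dimethoxyphenyl}-N,N-dimethylpropanamide | CN(C)C(=O)C[C@H](Oc1cc(O[Si](C)(C)C(C)(C)C)c(C/C=C(\C)CCC=C(C)C)c(O[Si](C)(C)C(C)(C)C)c1)c1cc(OC)c(O[Si](C)(C)C(C)(C)C)c(OC)c1 | intermediate
12 | O-triflyl iminium triflate of 11, the N,N-dimethyl-1-(triflyloxy)propan-1-iminium triflate with the (3S) ether centre unchanged (formed in the flask, not isolated) | C[N+](C)=C(OS(=O)(=O)C(F)(F)F)C[C@H](Oc1cc(O[Si](C)(C)C(C)(C)C)c(C/C=C(\C)CCC=C(C)C)c(O[Si](C)(C)C(C)(C)C)c1)c1cc(OC)c(O[Si](C)(C)C(C)(C)C)c(OC)c1.[O-]S(=O)(=O)C(F)(F)F | intermediate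
13 | ring-C iminium triflate, the N,N-dimethyl-(2S)-chroman-4-iminium triflate carrying the substituents of 14 (formed in the flask, not isolated) | C[N+](C)=C1C[C@@H](c2cc(OC)c(O[Si](C)(C)C(C)(C)C)c(OC)c2)Oc2cc(O[Si](C)(C)C(C)(C)C)c(C/C=C(\C)CCC=C(C)C)c(O[Si](C)(C)C(C)(C)C)c21.[O-]S(=O)(=O)C(F)(F)F | intermediate
14 | (2S)-5,7-bis[(tert-butyldimethylsilyl)oxy]-2-{4-[(tert-butyldimethylsilyl)oxy]-3,5-dimethoxyphenyl}-6-[(2E)-3,7-dimethylocta-2,6-dien-1-yl]-2,3-dihydro-4H-chromen-4-one | O=C1C[C@@H](c2cc(OC)c(O[Si](C)(C)C(C)(C)C)c(OC)c2)Oc2cc(O[Si](C)(C)C(C)(C)C)c(C/C=C(\C)CCC=C(C)C)c(O[Si](C)(C)C(C)(C)C)c21 | intermediate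
15 | (2S)-5,7-dihydroxy-2-(4-hydroxy-3,5-dimethoxyphenyl)-6-[(2E)-3,7-dimethylocta-2,6-dien-1-yl]-2,3-dihydro-4H-chromen-4-one | COc1cc([C@@H]2CC(=O)c3c(cc(O)c(C/C=C(\C)CCC=C(C)C)c3O)O2)cc(OC)c1O | target

**Step count**
Total steps: 8. Longest linear sequence: 7 steps (4 → 5 → 8 → 9 → 10 → 11 → 14 → 15); step 1 is the single step of the convergent branch.

**Steps most likely to fail**

Step 7. The activated amide may lose the aryloxide by β-elimination (retro-oxa-Michael at the enamine or keteniminium stage) before the hindered ortho carbon attacks, or the crowded iminium may resist hydrolysis. Fallback from 11 back to 14 by classical Friedel–Crafts acylation of the acid: the amide of 11 would be reduced with Cp2Zr(H)Cl (THF, rt) to (3S)-3-[3,5-bis(TBS-oxy)-4-geranylphenoxy]-3-[4-(TBS-oxy)-3,5-dimethoxyphenyl]propanal F1. Pinnick oxidation (NaClO2, NaH2PO4, 2-methyl-2-butene, t-BuOH/H2O) should give the corresponding (3S)-propanoic acid F2. Treatment with TFAA and 2,6-di-tert-butyl-4-methylpyridine in CH2Cl2 at 0 °C would form the mixed trifluoroacetic anhydride F3, which should acylate the same pair of equivalent ortho carbons and give 14.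

Step 5. Etherification may occur at the two flanked hydroxyls or twice (loss of site selectivity), and the activated benzylic carbinol may eliminate to the cinnamamide. Fallback from 3 back to 11, differentiating the hydroxyls before the coupling: 3 would be silylated exhaustively (TBSCl, imidazole, DMF) to 1,3,5-tris(TBS-oxy)-2-geranylbenzene F4. The unhindered silyl ether para to the geranyl chain would then be removed selectively (K2CO3, 1 equiv, MeOH/THF, 0 °C; the phenoxide formed slows further cleavage) to give 3,5-bis(TBS-oxy)-4-geranylphenol F5. Mitsunobu reaction of this single phenol with 9 (PPh3, DIAD, THF) should give 11 directly, so step 6 is no longer needed.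

Step 1. The very nucleophilic ring may be alkylated two or three times, the acid may cyclise the chain onto an ortho hydroxyl, and the allyl cation may scramble the olefin geometry. Fallback from 1 back to 3 by directed metalation: 1 would be converted into 1,3,5-tris(methoxymethoxy)benzene F6 (MOMCl, i-Pr2NEt, CH2Cl2). Lithiation between two acetal oxygens (n-BuLi, THF, 0 °C) would give 2-lithio-1,3,5-tris(methoxymethoxy)benzene F7. Alkylation with geranyl bromide (CuBr·SMe2 cat., −78 → 0 °C; direct displacement keeps the E olefin) should give 2-geranyl-1,3,5-tris(methoxymethoxy)benzene F8. Removal of the acetals with dilute HCl in MeOH at rt would return 3.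

**Further compounds**
F1 | step 7 | (3S)-3-{3,5-bis[(tert-butyldimethylsilyl)oxy]-4-[(2E)-3,7-dimethylocta-2,6-dien-1-yl]phenoxy}-3-{4-[(tert-butyldimethylsilyl)oxy]-3,5-dimethoxyphenyl}propanal | O=CC[C@H](Oc1cc(O[Si](C)(C)C(C)(C)C)c(C/C=C(\C)CCC=C(C)C)c(O[Si](C)(C)C(C)(C)C)c1)c1cc(OC)c(O[Si](C)(C)C(C)(C)C)c(OC)c1
F2 | step 7 | (3S)-3-{3,5-bis[(tert-butyldimethylsilyl)oxy]-4-[(2E)-3,7-dimethylocta-2,6-dien-1-yl]phenoxy}-3-{4-[(tert-butyldimethylsilyl)oxy]-3,5-dimethoxyphenyl}propanoic acid | OC(=O)C[C@H](Oc1cc(O[Si](C)(C)C(C)(C)C)c(C/C=C(\C)CCC=C(C)C)c(O[Si](C)(C)C(C)(C)C)c1)c1cc(OC)c(O[Si](C)(C)C(C)(C)C)c(OC)c1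
F3 | step 7 | mixed anhydride of acid F2 with trifluoroacetic acid (formed in the flask) | O=C(OC(=O)C(F)(F)F)C[C@H](Oc1cc(O[Si](C)(C)C(C)(C)C)c(C/C=C(\C)CCC=C(C)C)c(O[Si](C)(C)C(C)(C)C)c1)c1cc(OC)c(O[Si](C)(C)C(C)(C)C)c(OC)c1
F4 | step 5 | 1,3,5-tris[(tert-butyldimethylsilyl)oxy]-2-[(2E)-3,7-dimethylocta-2,6-dien-1-yl]benzene | CC(C)(C)[Si](C)(C)Oc1cc(O[Si](C)(C)C(C)(C)C)c(C/C=C(\C)CCC=C(C)C)c(O[Si](C)(C)C(C)(C)C)c1
F5 | step 5 | 3,5-bis[(tert-butyldimethylsilyl)oxy]-4-[(2E)-3,7-dimethylocta-2,6-dien-1-yl]phenol | Oc1cc(O[Si](C)(C)C(C)(C)C)c(C/C=C(\C)CCC=C(C)C)c(O[Si](C)(C)C(C)(C)C)c1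
F6 | step 1 | 1,3,5-tris(methoxymethoxy)benzene | COCOc1cc(OCOC)cc(OCOC)c1
F7 | step 1 | 2-lithio-1,3,5-tris(methoxymethoxy)benzene (formed in the flask) | [Li]c1c(OCOC)cc(OCOC)cc1OCOC
F8 | step 1 | 2-[(2E)-3,7-dimethylocta-2,6-dien-1-yl]-1,3,5-tris(methoxymethoxy)benzene | COCOc1cc(OCOC)c(C/C=C(\C)CCC=C(C)C)c(OCOC)c1
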